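At early times the monomer in chains comes up slowly, and that lag is the first thing to watch.

the same everywhere: free monomer 0.020 M

| charge | transfer agent | initiator | remark | time |
|---|---|---|---|---|
| cedar | 2 mM | 0.37 mol% | run made earlier |  |
| larch | 2 mM | 0.55 mol% | run made earlier |  |
| ash | 2 mM | 0.73 mol% | run made earlier |  |
| zeta | 2.00 mM | 1 mol% |  | 40 min |
| delta | 2.00 mM | 0.3 mol% |  | 40 min |

| run | time / min | monomer in chains / % | free monomer / % |
|---|---|---|---|
| cedar | 2.50 | 0.9 | 98.9 |
| cedar | 8.00 | 4.9 | 94.9 |
| cedar | 12.0 | 8.0 | 91.4 |
| cedar | 20.0 | 14.7 | 85.2 |
| larch | 1.50 | 0.7 | 99.6 |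
| larch | 4.00 | 2.6 | 97.8 |
| larch | 8.00 | 7.3 | 92.3 |
| larch | 20.0 | 21.2 | 79.0 |
| ash | 5.00 | 5.1 | 94.5 |
| ash | 10.0 | 12.7 | 86.9 |
| ash | 15.0 | 20.2 | 79.7 |
| ash | 20.0 | 26.6 | 73.2 |

(each reading ± 0.3 percentage points)
- the average divides the monomer in chains by the number of chains begun, living and dead together
- the earlier runs do not show the number of chains; that part of a forecast is a guess
- which of the two ends with the longer chains by the average number of monomer units in a chain (chains begun, living or dead) ("neither" if they lie within 10%) (zeta / delta / neither)
- average number of monomer units in a chain (chains begun, living or dead) at the end, zeta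
- average number of monomer units in a chain (chains begun, living or dead) at the end, delta

In ash, the logarithm of charged over remaining free monomer, taken from monomer in chains at 10.0 min and 20.0 min, reads a slope of 0.0173 min⁻¹ and a lag of 2.17 min. This reckoning supposes that free monomer falls exponentially after the lag, with a slope proportional to loading; a line through two readings does not show that. Folding slope, loading and time after the lag into one number gives B, the lifetimes of free monomer that a flask runs through: 0.899 for zeta and 0.270 for delta. The same number reckoned for cedar gives 14.5% in chains against a reading of 14.7%, so it carries conversion to another loading, though the readings stop at 20.0 min.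

One number is not enough for length, since chains are unseen. This reckoning guesses that each initiator begins one chain and that the transfer agent begins none, with 18.4 lags in the run. Length is then one minus exp(−B), divided by the loading: 59.3 for zeta and 78.8 for delta, which is longer.

The forecast says zeta, with 5.5 and 2.3, and parts from this reckoning over the chain count: “I assume they are mainly the 2 mM of transfer agent”.

    free monomer + initiator → living end + monomer in chains (k = 0.230 M⁻¹ s⁻¹)
    living end + transfer agent → dead chain (kL = 0.120 M⁻¹ s⁻¹)
    free monomer + living end → monomer in chains + living end, rate k3*[living end]*[free monomer] (k = 2.40 M⁻¹ s⁻¹)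

The flasks give 56.1 for zeta and 73.0 for delta, so delta ends longer. In zeta, B gave 59.3% in chains and the flask holds 56.1%, while living ends and dead chains sum to 0.200 mM. The neighbouring flask, zeta with 0.6 mol% of initiator, has B of 0.539, which reckons a length of 69.5. It ends at 65.0, with 39.0% in chains and 61.0% as free monomer.

The data are calculated from invented constants.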